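**Plan**
- Retrosynthesis cuts, in this order: the two butanoate esters (enzymatic unmasking of the lactol), the aryl C–O bond of the seven-membered lactone (ring-A carboxyl oxygen to the ring-B carbon lying between the ether carbon and the CH2OH carbon), the diaryl ether C–O bond (SNAr), and the bond from ring B to the lactol carbon (formylation).
- Forward: a ring-A fluoro-ester (4 steps) and a ring-B hydroxyphthalide, whose five-membered lactol ring is closed first (5 steps), are joined by SNAr; one acid step removes all protecting groups; the seven-membered ring is closed last.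
- Key event: oxidation of the ring-B phenol gives a six-membered spiro-acylal that ring-expands by a 1,2-acyloxy shift, so the ester oxygen on ring B is made from a C–H and is never carried as a protected phenol.
- Feature that allows it: in ring B the free OH is para to the ether carbon and the carbon ortho to that ether carbon still bears H, while the ring-A CO2H hangs from the ether oxygen through two ring carbons.
- Stereochemistry: the lactol carbon is the only stereocentre; its epimers interconvert by ring–chain tautomerism, a hydrolase-catalysed dynamic kinetic resolution converts both into the (S)-ester, and the same enzyme unmasks it without base.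

Key step: step 12

Assumption: the lactol carbon is configurationally labile, and subtilisin is assumed to keep its usual preference for secondary alcohols (opposite to lipases; fused aryl carbon as large, ring oxygen as medium substituent), which corresponds to the (S)-lactol; the final product must be handled cold and free of base.

Step 1
Reactants: 1 3-fluoro-5-methylphenol
Product: 2 1-fluoro-3-(methoxymethoxy)-5-methylbenzene
Conditions: MOMCl, iPr2NEt, CH2Cl2, 0 °C to rt
Reagents that add atoms: chloromethyl methyl ether (COCCl)
Why: O-alkylation of the phenol gives the acetal ether that later serves as ortho-directing group and is removed by acid.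

Step 2
Reactants: 2 1-fluoro-3-(methoxymethoxy)-5-methylbenzene
Product: 4 2-fluoro-6-(methoxymethoxy)-4-methylbenzaldehyde, via aryllithium 3 (not isolated)
Conditions: n-BuLi, THF, −78 °C; DMF, −78 to 0 °C; aq. NH4Cl
Reagents that add atoms: N,N-dimethylformamide (CN(C)C=O)
Why: Directed ortho-lithiation should go to the CH flanked by F and OMOM (combined directing effect), and DMF traps the aryllithium as the aldehyde.

Step 3
Reactants: 4 2-fluoro-6-(methoxymethoxy)-4-methylbenzaldehyde
Product: 5 3-bromo-2-fluoro-6-(methoxymethoxy)-4-methylbenzaldehyde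
Conditions: NBS, MeCN, 0 °C to rt, dark
Reagents that add atoms: N-bromosuccinimide (O=C1CCC(=O)N1Br)
Why: Electrophilic aromatic bromination is steered para to the OMOM donor and meta to CHO, to the CH between F and CH3.

Step 4
Reactants: 5 3-bromo-2-fluoro-6-(methoxymethoxy)-4-methylbenzaldehyde
Product: 6 4-methoxybenzyl 2-fluoro-3-formyl-4-(methoxymethoxy)-6-methylbenzoate
Conditions: Pd(OAc)2 (3 mol%), Xantphos (6 mol%), CO (1 atm), 4-methoxybenzyl alcohol, Et3N, toluene, 90 °C
Reagents that add atoms: carbon monoxide ([C-]#[O+]); 4-methoxybenzyl alcohol (COc1ccc(CO)cc1)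
Why: Alkoxycarbonylation catalysed by zerovalent palladium (oxidative addition, CO insertion, alcoholysis) should turn the aryl bromide into an acid-labile ester while the aryl fluoride and the aldehyde stay untouched.

Step 5
Reactants: 7 4-(benzyloxy)phenol
Product: 8 4-(benzyloxy)-2,6-bis(hydroxymethyl)phenol
Conditions: 37% aq. CH2O, NaOH (1.1 equiv), H2O/THF, rt; AcOH
Reagents that add atoms: formaldehyde (C=O)
Why: Lederer–Manasse hydroxymethylation: the phenoxide attacks formaldehyde at both free ortho positions, the para position being blocked by OBn.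

Step 6
Reactants: 8 4-(benzyloxy)-2,6-bis(hydroxymethyl)phenol
Product: 9 [6-(benzyloxy)-2,2-dimethyl-4H-1,3-benzodioxin-8-yl]methanol
Conditions: 2,2-dimethoxypropane, TsOH·H2O (cat.), acetone, rt
Reagents that add atoms: 2,2-dimethoxypropane (COC(C)(C)OC)
Why: Acid-catalysed transketalisation ties the phenol and one of the two equivalent CH2OH groups into a six-membered acetonide, leaving one primary alcohol free.

Step 7
Reactants: 9 [6-(benzyloxy)-2,2-dimethyl-4H-1,3-benzodioxin-8-yl]methanol
Product: 11 methyl 6-(benzyloxy)-2,2-dimethyl-4H-1,3-benzodioxine-8-carboxylate, via aldehyde 10 (not isolated)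
Conditions: MnO2, CH2Cl2, rt; filter; I2, KOH, MeOH, 0 °C
Reagents that add atoms: methanol (CO)
Why: MnO2 oxidises the benzylic alcohol to the aldehyde and I2/KOH in methanol converts this into the methyl ester (oxidative esterification) under basic conditions that keep the acetonide.

Step 8
Reactants: 11 methyl 6-(benzyloxy)-2,2-dimethyl-4H-1,3-benzodioxine-8-carboxylate
Product: 14 rac-4-(benzyloxy)-3-hydroxyphthalide fused at C6/C7 to a 2,2-dimethyl-4H-1,3-dioxine ring (acetonide of the 7-OH and the 6-CH2OH), via arylmagnesium amide 12 (not isolated), via formyl ester 13 (not isolated)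
Conditions: TMP2Mg·2LiCl, THF, −20 °C; DMF; 1 M aq. LiOH, rt; 1 M HCl to pH 4, 0 °C
Reagents that add atoms: N,N-dimethylformamide (CN(C)C=O); lithium hydroxide ([Li+].[OH-])
Why: Ester-directed ortho-magnesiation should occur at the CH flanked by CO2Me and OBn, DMF formylates it, and hydroxide cleaves the ester with help of the neighbouring formyl group so that acidification closes the racemic 3-hydroxyphthalide.

Step 9
Reactants: 14 rac-4-(benzyloxy)-3-hydroxyphthalide 6,7-acetonide
Product: 15 rac-3,4-dihydroxyphthalide fused at C6/C7 to the same acetonide ring (debenzylated 14)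
Conditions: H2 (1 atm), Pd/C (10%), EtOAc, rt
Reagents that add atoms: none
Why: Hydrogenolysis of the aryl benzyl ether frees the phenol, while the lactol (masked aldehyde) and the acetonide should survive at 1 atm.

Step 10
Reactants: 15 rac-3,4-dihydroxyphthalide 6,7-acetonide; 6 4-methoxybenzyl 2-fluoro-3-formyl-4-(methoxymethoxy)-6-methylbenzoate
Product: 16 rac-4-methoxybenzyl 3-formyl-4-(methoxymethoxy)-6-methyl-2-(aryloxy)benzoate in which the aryloxy oxygen is the C4 oxygen of lactol 15
Conditions: K2CO3, DMF, rt to 45 °C; pH 4 work-up
Reagents that add atoms: none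
Why: SNAr (addition–elimination): the only free phenol of 15 displaces fluoride activated by ortho-CHO and ortho-ester, the lactol reacting in its open carboxylate form and reclosing on acidification.

Step 11
Reactants: 16 protected diaryl ether
Product: 17 rac-3-formyl-4-hydroxy-6-methyl-2-{[3,7-dihydroxy-6-(hydroxymethyl)-1-oxo-1,3-dihydroisobenzofuran-4-yl]oxy}benzoic acid
Conditions: TFA/CH2Cl2 (1:3), anisole, H2O (5 equiv), 0 °C to rt
Reagents that add atoms: none
Why: One acidolysis should remove the 4-methoxybenzyl ester (to the free acid), the MOM ether and the acetonide, with anisole trapping the benzylic cation and water taking up acetone and formaldehyde.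

Step 12
Reactants: 17 seco-acid
Product: 20 rac-salazinic acid (1,4,10-trihydroxy-5-(hydroxymethyl)-8-methyl-3,7-dioxo-1,3-dihydro-7H-isobenzofuro[4,5-b][1,4]benzodioxepine-11-carbaldehyde), via oxocarbenium ion 18 (not isolated), via spiro-acylal 19 (not isolated)
Conditions: PhI(OCOCF3)2 (1.05 equiv), (CF3)2CHOH (dry), 3 Å MS, −20 °C; then TFA (5 equiv), rt
Reagents that add atoms: none
Why: Proposed new method: PhI(OCOCF3)2 oxidises the ring-B phenol (para to the aryloxy oxygen) to the O-aryl quinone oxocarbenium ion 18, which the ring-A carboxyl captures at the ether carbon to give spiro-acylal 19 (a six-membered 1,3-benzodioxin-4-one, the type of compound formed when 2-(4-hydroxyphenoxy)benzoic acids are oxidised); acid in the ionising solvent re-opens this acylal reversibly, the carboxyl oxygen then adds in a conjugate sense to the neighbouring CH carbon of the dienone (β to its C=O), and enolisation aromatises ring B irreversibly. The net change is a 1,2-acyloxy shift with ring expansion; its closest known relatives are the acid-promoted 1,2-acyloxy migration of quinol esters (dienone–phenol type), the Thiele–Winter acetoxylation of quinones and the acid-catalysed substitution of quinone monoketals at the carbon next to the ketal carbon, and what is new is its use on a spiro-acylal to make a depsidone. The seven-membered lactone is closed by ring expansion of the six-membered spiro ring, formally a 7-exo-trig oxa-conjugate addition. No lasting stereocentre is created: the spiro carbon is lost on aromatisation and the lactol carbon stays racemic. The step needs oxidation of ring B and not ring A (the ring-B phenol has a para oxygen donor, the ring-A phenol is deactivated by ortho-CHO and para-CO2H), attack at the CH carbon and not at the substituted ortho carbon (only the CH adduct can aromatise, the other additions revert), and capture by the tethered carboxyl and not by water or a second equivalent of oxidant (dry non-nucleophilic solvent, one equivalent of oxidant).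

Step 13
Reactants: 20 rac-salazinic acid
Product: 21 (1S)-1-(butanoyloxy)-5-[(butanoyloxy)methyl] derivative of salazinic acid (lactol O-butanoate and benzylic O-butanoate)
Conditions: subtilisin A (Bacillus licheniformis protease), 2,2,2-trifluoroethyl butanoate, Et3N (10 mol%), THF, 35 °C
Reagents that add atoms: 2,2,2-trifluoroethyl butanoate (CCCC(=O)OCC(F)(F)F)
Why: Hydrolase-catalysed acyl transfer with dynamic kinetic resolution: the lactol epimers interconvert by base-assisted ring–chain tautomerism while the enzyme should acylate only the (S)-lactol (and the primary alcohol, not the hydrogen-bonded phenols), so the enzyme sets the stereocentre.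

Step 14
Reactants: 21 (1S)-dibutanoate
Product: 22 (1S)-salazinic acid
Conditions: subtilisin A, n-BuOH, THF/t-BuOMe, 3 Å MS, 5 °C; filter, evaporate cold
Reagents that add atoms: none
Why: Enzymatic transesterification to n-butanol with the matched enzyme (reverse of step 13) cleaves both butanoates at the acyl carbon, so no bond at the stereocentre is broken (retention) and no base is present to open the lactol.

**Compound list**
1 | 3-fluoro-5-methylphenol | Cc1cc(O)cc(F)c1 | starting material
2 | 1-fluoro-3-(methoxymethoxy)-5-methylbenzene | COCOc1cc(C)cc(F)c1 | intermediate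
3 | [2-fluoro-6-(methoxymethoxy)-4-methylphenyl]lithium | COCOc1cc(C)cc(F)c1[Li] | intermediate
4 | 2-fluoro-6-(methoxymethoxy)-4-methylbenzaldehyde | COCOc1cc(C)cc(F)c1C=O | intermediate
5 | 3-bromo-2-fluoro-6-(methoxymethoxy)-4-methylbenzaldehyde | COCOc1cc(C)c(Br)c(F)c1C=O | intermediate
6 | 4-methoxybenzyl 2-fluoro-3-formyl-4-(methoxymethoxy)-6-methylbenzoate | COCOc1cc(C)c(C(=O)OCc2ccc(OC)cc2)c(F)c1C=O | intermediate
7 | 4-(benzyloxy)phenol | Oc1ccc(OCc2ccccc2)cc1 | starting material
8 | 4-(benzyloxy)-2,6-bis(hydroxymethyl)phenol | OCc1cc(OCc2ccccc2)cc(CO)c1O | intermediate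
9 | [6-(benzyloxy)-2,2-dimethyl-4H-1,3-benzodioxin-8-yl]methanol | CC1(C)OCc2cc(OCc3ccccc3)cc(CO)c2O1 | intermediate
10 | 6-(benzyloxy)-2,2-dimethyl-4H-1,3-benzodioxine-8-carbaldehyde | CC1(C)OCc2cc(OCc3ccccc3)cc(C=O)c2O1 | intermediate
11 | methyl 6-(benzyloxy)-2,2-dimethyl-4H-1,3-benzodioxine-8-carboxylate | COC(=O)c1cc(OCc2ccccc2)cc2COC(C)(C)Oc12 | intermediate
12 | [6-(benzyloxy)-8-(methoxycarbonyl)-2,2-dimethyl-4H-1,3-benzodioxin-7-yl](2,2,6,6-tetramethylpiperidin-1-yl)magnesium | COC(=O)c1c([Mg]N2C(C)(C)CCCC2(C)C)c(OCc2ccccc2)cc2COC(C)(C)Oc12 | intermediate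
13 | methyl 6-(benzyloxy)-7-formyl-2,2-dimethyl-4H-1,3-benzodioxine-8-carboxylate | COC(=O)c1c(C=O)c(OCc2ccccc2)cc2COC(C)(C)Oc12 | intermediate
14 | rac-4-(benzyloxy)-3-hydroxyphthalide fused at C6/C7 to a 2,2-dimethyl-4H-1,3-dioxine ring (acetonide of 7-OH and 6-CH2OH) | O=C1OC(O)c2c(OCc3ccccc3)cc3COC(C)(C)Oc3c12 | intermediate
15 | rac-3,4-dihydroxyphthalide fused at C6/C7 to the same acetonide ring | O=C1OC(O)c2c(O)cc3COC(C)(C)Oc3c12 | intermediate
16 | rac-4-methoxybenzyl 3-formyl-4-(methoxymethoxy)-6-methyl-2-(aryloxy)benzoate, aryloxy = C4 oxygen of 15 | COCOc1cc(C)c(C(=O)OCc2ccc(OC)cc2)c(Oc2cc3COC(C)(C)Oc3c3C(=O)OC(O)c23)c1C=O | intermediate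
17 | rac-3-formyl-4-hydroxy-6-methyl-2-{[3,7-dihydroxy-6-(hydroxymethyl)-1-oxo-1,3-dihydroisobenzofuran-4-yl]oxy}benzoic acid | Cc1cc(O)c(C=O)c(Oc2cc(CO)c(O)c3c2C(O)OC3=O)c1C(=O)O | intermediate
18 | O-aryl quinone oxocarbenium ion from 17 (ring B oxidised) | Cc1cc(O)c(C=O)c([O+]=C2C=C(CO)C(=O)C3=C2C(O)OC3=O)c1C(=O)O | intermediate
19 | spiro-acylal: spiro[1,3-benzodioxine-2,1'-cyclohexa-2',5'-diene]-4,4'-dione carrying the hydroxyphthalide ring (mixture of diastereomers) | Cc1cc(O)c(C=O)c2c1C(=O)OC1(O2)C=C(CO)C(=O)C3=C1C(O)OC3=O | intermediate
20 | rac-salazinic acid | Cc1cc(O)c(C=O)c2c1C(=O)Oc1c(CO)c(O)c3c(c1O2)C(O)OC3=O | intermediate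
21 | (1S)-salazinic acid 1-O-butanoate 5-CH2-O-butanoate | Cc1cc(O)c(C=O)c2c1C(=O)Oc1c(COC(=O)CCC)c(O)c3c(c1O2)[C@@H](OC(=O)CCC)OC3=O | intermediate
22 | (1S)-salazinic acid, (1S)-1,4,10-trihydroxy-5-(hydroxymethyl)-8-methyl-3,7-dioxo-1,3-dihydro-7H-isobenzofuro[4,5-b][1,4]benzodioxepine-11-carbaldehyde | Cc1cc(O)c(C=O)c2c1C(=O)Oc1c(CO)c(O)c3c(c1O2)[C@@H](O)OC3=O | target

**Totals**
Total steps: 14. Longest linear sequence: 10 steps (steps 5 to 14).

**Steps most likely to fail**

Step 12 (proposed new method). The spiro-acylal may not re-ionise and expand, the cation may be hydrolysed with cleavage of the diaryl ether, or an external nucleophile may be taken up instead of the carboxyl. The fallback uses known chemistry only and makes the same aryl C–O bond by copper-catalysed Ullmann-type intramolecular O-arylation of the carboxylate. It sets out from 15: NBS (MeCN, 0 °C) brominates the single free position ortho to the phenol to give the bromophenol lactol F1; SNAr with 6 (K2CO3, DMF) gives the bromo diaryl ether F2; TFA/anisole/water gives the bromo seco-acid F3; CuI (cat.), 1,10-phenanthroline, Cs2CO3, DMF, 90 °C closes the seven-membered lactone and comes back to the route at 20.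

Step 13. The enzyme may acylate the bulky, poorly soluble lactol too slowly, acylation may outrun epimerisation, or non-enzymatic acylation may erode the selectivity; step 14 depends on the same enzyme. The fallback sets the centre chemically at the stage where the lactol OH is the only free hydroxyl. From 16, benzotetramisole (5 mol%), propanoic anhydride and iPr2NEt in CHCl3 at 0 °C (acylative dynamic kinetic resolution by a chiral isothiourea; whichever catalyst enantiomer delivers the drawn ester is taken) should give the (S)-lactol propanoate F4. TFA/anisole/water then gives the seco-acid propanoate F5, the conditions of step 12 give salazinic acid (1S)-1-O-propanoate F6, and subtilisin A/n-BuOH as in step 14 comes back to the route at 22.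

Step 8. Metalation may be incomplete or go to the other CH next to OBn, or the arylmagnesium may attack the ester of a second molecule. The fallback changes the directing group to the lithium carboxylate: from 11, LiOH (MeOH/H2O, 50 °C) gives the acid F7; s-BuLi/TMEDA (2.2 equiv, THF, −78 °C) lithiates ortho to the carboxylate at the CH also flanked by OBn, and DMF followed by pH 4 work-up closes the lactol and comes back to the route at 14.

Further compounds
F1 | step 12 | rac-5-bromo-3,4-dihydroxyphthalide 6,7-acetonide (15 brominated ortho to the phenol) | O=C1OC(O)c2c(O)c(Br)c3COC(C)(C)Oc3c12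
F2 | step 12 | bromo analogue of 16 (Br on the ring-B CH) | COCOc1cc(C)c(C(=O)OCc2ccc(OC)cc2)c(Oc2c(Br)c3COC(C)(C)Oc3c3C(=O)OC(O)c23)c1C=O
F3 | step 12 | bromo analogue of 17 (Br on the ring-B CH) | Cc1cc(O)c(C=O)c(Oc2c(Br)c(CO)c(O)c3c2C(O)OC3=O)c1C(=O)O
F4 | step 13 | (S)-lactol O-propanoate of 16 | COCOc1cc(C)c(C(=O)OCc2ccc(OC)cc2)c(Oc2cc3COC(C)(C)Oc3c3c2[C@@H](OC(=O)CC)OC3=O)c1C=O
F5 | step 13 | (S)-lactol O-propanoate of 17 | Cc1cc(O)c(C=O)c(Oc2cc(CO)c(O)c3c2[C@@H](OC(=O)CC)OC3=O)c1C(=O)O
F6 | step 13 | (1S)-salazinic acid 1-O-propanoate | Cc1cc(O)c(C=O)c2c1C(=O)Oc1c(CO)c(O)c3c(c1O2)[C@@H](OC(=O)CC)OC3=O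
F7 | step 8 | 6-(benzyloxy)-2,2-dimethyl-4H-1,3-benzodioxine-8-carboxylic acid | OC(=O)c1cc(OCc2ccccc2)cc2COC(C)(C)Oc12
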